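## Analysis of the target

The target 17 is (2R,3S,3aR,5S)-5,7-dimethoxy-2-methyl-3a-(prop-2-en-1-yl)-3-(3,4,5-trimethoxyphenyl)-3,3a,4,5-tetrahydro-1-benzofuran-6(2H)-one. A five-membered oxygen ring A (O1, C2, C3, C3a, C7a) is fused along C3a–C7a to a carbocycle B (C3a, C4, C5, C6, C7, C7a), in which O1–C7a=C7(OMe)–C6=O is a vinylogous ester. Three contiguous stereocentres lie on ring A: the C2 methyl and the C3 aryl group are trans, and the allyl group on the quaternary C3a is anti to aryl and so syn to the methyl group. The fourth centre, C5, carries a methoxy group syn to allyl. Because C3 must stay near the plane of the enol ether, allyl is pseudo-axial on ring B and this methoxy group is then pseudo-axial too, so equilibration cannot be relied on to favour it. C5 is α to the C6 ketone and epimerises with acid or base; the terminal alkene excludes ozone and hydrogenation, and the enol ether and the electron-rich arene tolerate only mild acid. The difficulty is the quaternary C3a shared by both rings next to C3, together with a labile C5 that no neighbour controls. The strategy reads O1–C2(Me)–C3(aryl)–C3a–C7a as a γ-butyrolactone whose C2–C3 bond is a homoallylic alcohol bond, with C3a as the central carbon of an allyl unit and C4 as its exocyclic methylene. Ring A then comes from acetaldehyde and a 2-(methoxycarbonyl)allyl metal reagent, and C4 remains an acceptor carbon for C5–C7. In such a reagent the aryl group is cis to the metal-bearing CH2 and axial in the chair transition state, so the addition is expected to be syn and to give the 2,3-cis lactone; C2 is therefore inverted when ring A is re-formed at the end.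

## Retrosynthetic reasoning

**C5–H.** The last disconnection removes only the configuration at C5: 17 is traced to its C5-epimeric mixture 15 through the common lithium dienolate 16. C5 is α to a ketone from 13 onward and would not survive the base that closes ring B. It is therefore left unset and fixed at the end by protonation anti to the pseudo-axial allyl group. Compounds 12–15 can then be carried as epimer pairs without loss.

**O1–C2.** Ring A of 15 is cut at O1–C2, not at the enol ether bond O1–C7a. This gives hydroxy dione 14, in which the enol oxygen on C7a is the nucleophile and the C2 carbinol the electrophile. The forward closure is a substitution with inversion at C2. The cut is placed here because the lactone-forming step delivers C2 and C3 cis, and an acid condensation at O1–C7a would keep that relationship. Inversion makes it trans without an extra step.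

**C7–C7a.** 14 is opened at C7–C7a to keto lactone 13. Forward, this is a Claisen acylation in which the C7 enolate of the methoxymethyl ketone attacks the lactone carbonyl C7a. Ring B closes with the oxygens at C6 and C7a in place, and the C2 hydroxyl needed for the inversion is released. Only the C7 enolate can reach C7a.

**C6 mask, C3a–allyl and C4–C5.** 13 comes from hydrazone 12 by hydrolysis. 12 is cut at the allyl–C3a bond and at C4–C5, giving lactone enolate 11 and then the methylene lactone 7 and azaenolate 10 of hydrazone 9, made from the symmetrical ketone 8. The cut follows the polarity of the lactone: C4 of 7 is an acceptor and C3a becomes a donor after the addition, so both bonds form in one flask. In the cis-lactone the C3 aryl and C2 methyl lie on the same face and together direct the allyl group to the other face.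

**C2–C3 and O1–C7a (key).** 7 is cut at C2–C3 and at the acyl–oxygen bond to give acetaldehyde 5 and bromomethyl cinnamate 4, with silyl ether 6 between them. This makes ring A, both its stereocentres and the absolute configuration from two achiral partners in one catalytic operation. The methylene group left over is the acceptor that ring B needs. Forward, the allylchromium reagent from 4 must react through its aryl-bearing carbon, syn, and on one face of 5.

**4 from 1 and 2.** 4 is the allylic transposition product of alcohol 3, the Morita–Baylis–Hillman adduct of aldehyde 1 and acrylate 2. These are two robust steps from bulk chemicals, so the risk sits in the key step.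

## Alternatives that were turned down

**Alternative 1:** The disconnection is C4–C5 and C3a–allyl on a preformed β-aryl-γ-methyl methylene lactone, taken as the strategic step. Forward, the lithium azaenolate 10 adds to the methylene group and the lactone enolate is allylated anti to aryl, giving A1.
- For: two C–C bonds and the quaternary centre form in one flask from simple reagents. The same reaction type serves the chosen route as step 5, so on this operation the two are equal.
- Against: no ring closes. Only C3a is set with confidence (C5 arises unselectively). It also presupposes an enantiopure lactone, so the C2–C3 bond and the absolute configuration are left to an unnamed earlier step. In the 2,3-trans series of A1 the C2 methyl lies on the face from which allyl must enter, so the facial bias rests on aryl alone.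
- Comparison: the chosen strategy contains this step and adds the one that creates ring A, its two stereocentres and the absolute configuration from two-step material.

**Alternative 2:** The disconnection cuts C4–C5 and C7–C7a together, building ring B from ketone 8 and formyl lactone A2. Forward, the enolate of 8 adds to the aldehyde, the second enolate acylates on the lactone carbonyl, and acid re-closes ring A and dehydrates to the 4,5-dehydro compound A3.
- For: ring B with both methoxy groups forms in one cascade, with no hydrazone to attach and remove. On convergence of the ring B construction it is stronger than the chosen route.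
- Against: the formyl group on the doubly activated quaternary carbon of A2 is open to retro-Claisen loss under the basic cascade, and the aldehyde is hindered. A3 is one oxidation level too high, so C4=C5 must be reduced selectively beside C7=C7a and the allyl group, at a β-carbon next to a quaternary centre. C5 is then set by enolate protonation anyway. A2 needs the 2,3-trans lactone plus formylation and C-allylation, because the acid closure retains C2.
- Comparison: the chosen route reaches the right oxidation level directly, since C4 enters as a methylene acceptor, at the price of two hydrazone steps.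

**Alternative 3:** The disconnection is O1–C2 and C2–C3 by [4+1] annulation on an ortho-quinone methide of an aromatic ring B, with C3a–allyl made later by dearomatisation. Forward, a chiral ammonium ylide adds at C3 and the phenoxide closes ring A to the trans-dihydrobenzofuran A4, whose ester is the latent methyl group.
- For: ring A forms with the correct trans C2/C3 relationship and absolute configuration directly. Here it is stronger than the chosen strategy, which obtains 2,3-cis and must invert C2. The arene carries the C5, C6 and C7 oxygens.
- Against: the ester-to-methyl change costs three steps. The benzyl group cannot be removed by hydrogenation once allyl is present. The decisive C3a–allyl bond needs para-selective C-allylation of a phenol at a substituted ring-fusion carbon, in competition with O-allylation. That gives a dienone of the A3 type, which still needs selective reduction and C5 protonation.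
- Comparison: it is longer, and its least secure step falls late on valuable material. The chosen strategy places its main risk on two-step material and makes the quaternary centre by enolate alkylation under matched substrate control.

Key step: step 3

Remark on the chemistry: the γ-aryl 2-(methoxycarbonyl)allyl chromium reagent is taken to add syn (aryl axial in the chair), as γ-substituted reagents of this class do, and 1,3-dimethoxyacetone (8) is taken as a catalogue ketone.

## Route

Step 1
Reactants: 1 3,4,5-trimethoxybenzaldehyde; 2 methyl acrylate
Product: 3 methyl 2-[hydroxy(3,4,5-trimethoxyphenyl)methyl]prop-2-enoate (racemic)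
Conditions: 1,4-diazabicyclo[2.2.2]octane (1 equiv), 2 (3 equiv), 1,4-dioxane/H2O 1:1, rt
Reagents that add atoms: none
Why: Morita–Baylis–Hillman reaction: the amine adds to the acrylate and the zwitterionic enolate attacks the aldehyde; the aqueous medium offsets the low reactivity of the electron-rich aldehyde, and the racemic carbinol centre is erased in step 2.

Step 2
Reactants: 3 methyl 2-[hydroxy(3,4,5-trimethoxyphenyl)methyl]prop-2-enoate
Product: 4 methyl (2Z)-2-(bromomethyl)-3-(3,4,5-trimethoxyphenyl)prop-2-enoate
Conditions: 48% aq. HBr, conc. H2SO4, CH2Cl2, 0 °C → rt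
Reagents that add atoms: hydrogen bromide, Br
Why: Acid ionises the doubly activated benzylic alcohol and bromide is captured at the CH2 terminus (allylic transposition under thermodynamic control), which places aryl trans to the ester and gives the Z bromide.

Step 3
Reactants: 4 methyl (2Z)-2-(bromomethyl)-3-(3,4,5-trimethoxyphenyl)prop-2-enoate; 5 acetaldehyde
Product: 7 (4S,5S)-5-methyl-3-methylidene-4-(3,4,5-trimethoxyphenyl)oxolan-2-one (cis-lactone), via syn silyl ether 6 (not isolated)
Conditions: CrCl2 (10 mol %), 3,6-di-tert-butyl-1,8-bis(4-isopropyl-4,5-dihydrooxazol-2-yl)-9H-carbazole (one antipode, 12 mol %), i-Pr2NEt (20 mol %), Mn powder (2 equiv), Me3SiCl (1.5 equiv), 5 (3 equiv), THF, 0 °C → rt, slow addition of 4; then 1 M aq. HCl, rt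
Reagents that add atoms: none
Why: CrCl2 (divalent chromium), bound to the tridentate bisoxazoline and regenerated by Mn, reduces the allylic C–Br bond of 4 to a σ-allyl species of trivalent chromium that carries the metal on CH2 and keeps aryl cis to it (trans to the ester). This adds to acetaldehyde with allylic transposition through a six-membered chair, so the aryl-bearing carbon forms C2–C3 and the methylene becomes exocyclic; the closest known reaction type is the chromium-catalysed asymmetric 2-(alkoxycarbonyl)allylation of aldehydes that ends in lactonization. Me3SiCl takes the alkoxide off chromium as silyl ether 6 and so turns the catalyst over. Aqueous HCl then frees the hydroxyl, which closes ring A by 5-exo-trig attack on the ester carbonyl (O1–C7a) with loss of methanol. C3 is set relative to C2 by the chair: the aldehyde methyl is equatorial and aryl, being cis to CH2–Cr, is axial, which gives the syn adduct and hence the cis-lactone. The absolute configuration of C2, and with it C3, is set by the ligand, whose antipode is chosen for attack on the Re face of acetaldehyde. The step needs branched regioselectivity, which the closed transition state secures, and suppression of reductive dimerisation of 4, which slow addition of the bromide secures.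

Step 4
Reactants: 8 1,3-dimethoxypropan-2-one
Product: 9 1,3-dimethoxypropan-2-one N,N-dimethylhydrazone
Conditions: Me2NNH2 (1.5 equiv), AcOH (cat.), EtOH, reflux; distillation
Reagents that add atoms: N,N-dimethylhydrazine, CN(C)N
Why: Condensation of a symmetrical ketone with the hydrazine; the hydrazone masks the carbonyl group and makes one of the two equivalent α-carbons (the future C5) a carbon nucleophile on lithiation.

Step 5
Reactants: 9 1,3-dimethoxypropan-2-one N,N-dimethylhydrazone; 7 (4S,5S)-5-methyl-3-methylidene-4-(3,4,5-trimethoxyphenyl)oxolan-2-one
Product: 12 (3R,4S,5S)-3-[3-(2,2-dimethylhydrazinylidene)-2,4-dimethoxybutyl]-5-methyl-3-(prop-2-en-1-yl)-4-(3,4,5-trimethoxyphenyl)oxolan-2-one (both epimers at the methoxy-bearing chain carbon), via lithium azaenolate 10 (not isolated), via lithium lactone enolate 11 (not isolated)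
Conditions: 9, LiN(i-Pr)2 (1.1 equiv), THF, −78 °C; slow addition of 7, −78 °C; allyl bromide (2 equiv), DMPU, −78 → −20 °C
Reagents that add atoms: allyl bromide, C=CCBr
Why: Azaenolate 10 adds to the unhindered exocyclic methylene of 7 (Michael addition, C4–C5) and the lactone enolate 11 is C-allylated in the same flask (tandem conjugate addition–alkylation). In 11 the C3 aryl and the C2 methyl lie on one face, so allyl enters from the other and ends anti to aryl (3aR in the target numbering); C5 is not controlled here and is set in step 9.

Step 6
Reactants: 12 the hydrazone lactone of step 5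
Product: 13 (3R,4S,5S)-3-(2,4-dimethoxy-3-oxobutyl)-5-methyl-3-(prop-2-en-1-yl)-4-(3,4,5-trimethoxyphenyl)oxolan-2-one (both epimers at the methoxy-bearing chain carbon)
Conditions: sat. aq. oxalic acid, Et2O, rt
Reagents that add atoms: water, O
Why: Mild two-phase hydrazone hydrolysis in which the hydrazine is drawn into the acid phase; lactone, alkene and aryl ethers are inert and no stereocentre other than the still unset C5 is touched.

Step 7
Reactants: 13 the keto lactone of step 6
Product: 14 (4R)-4-[(1S,2S)-2-hydroxy-1-(3,4,5-trimethoxyphenyl)propyl]-2,6-dimethoxy-4-(prop-2-en-1-yl)cyclohexane-1,3-dione (both epimers at C6, C2 enolised)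
Conditions: KOt-Bu (2.5 equiv), THF, 0 °C; AcOH (2.5 equiv), −20 °C; extractive work-up, crude 14 used at once
Reagents that add atoms: none
Why: Intramolecular Claisen (Dieckmann-type) acylation: only the enolate at C7 can reach the lactone carbonyl through a six-membered transition state, the tetrahedral intermediate expels the C2 alkoxide and the product is drawn off as its stabilised dione enolate. C2, C3 and C3a are not enolisable and stay as set.

Step 8
Reactants: 14 the hydroxy dione of step 7
Product: 15 (2R,3S,3aR)-5,7-dimethoxy-2-methyl-3a-(prop-2-en-1-yl)-3-(3,4,5-trimethoxyphenyl)-3,3a,4,5-tetrahydro-1-benzofuran-6(2H)-one (both C5 epimers)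
Conditions: PPh3 (1.5 equiv) and diisopropyl azodicarboxylate (1.5 equiv) premixed in THF, 0 °C; slow addition of 14 (high dilution), 0 °C → rt
Reagents that add atoms: none
Why: Intramolecular Mitsunobu etherification: the betaine deprotonates the acidic dione enol, the C2 hydroxyl becomes an oxyphosphonium leaving group and the enolate oxygen on C7a displaces it (5-exo-tet) with inversion, which turns the 2,3-cis relationship inherited from 7 into trans (2R). Closure through the C6 oxygen would give a bridged seven-membered ether and C-attack at C7 a quaternary carbon, so O-attack from C7a should prevail.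

Step 9
Reactants: 15 the C5-epimeric mixture of step 8
Product: 17 (2R,3S,3aR,5S)-5,7-dimethoxy-2-methyl-3a-(prop-2-en-1-yl)-3-(3,4,5-trimethoxyphenyl)-3,3a,4,5-tetrahydro-1-benzofuran-6(2H)-one (target), via lithium dienolate 16 (not isolated)
Conditions: LiN(SiMe3)2 (1.2 equiv), THF, −78 °C; 2,6-di-tert-butyl-4-methylphenol (3 equiv), THF, −78 °C; sat. aq. NH4Cl, −78 °C
Reagents that add atoms: none
Why: Kinetic, diastereoselective protonation of an enolate: C5–H is the only acidic proton, so both epimers give one dienolate 16. The pseudo-axial allyl group on C3a screens the upper face of C5, so the hindered phenol should deliver the proton anti to allyl and leave the methoxy group syn to allyl (5S).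

## Compound list

1 | 3,4,5-trimethoxybenzaldehyde | COc1cc(C=O)cc(OC)c1OC | starting material
2 | methyl acrylate | C=CC(=O)OC | starting material
3 | methyl 2-[hydroxy(3,4,5-trimethoxyphenyl)methyl]prop-2-enoate (racemic) | C=C(C(=O)OC)C(O)c1cc(OC)c(OC)c(OC)c1 | intermediate
4 | methyl (2Z)-2-(bromomethyl)-3-(3,4,5-trimethoxyphenyl)prop-2-enoate | BrC/C(C(=O)OC)=C\c1cc(OC)c(OC)c(OC)c1 | intermediate
5 | acetaldehyde | CC=O | starting material
6 | methyl (3S,4S)-2-methylidene-3-(3,4,5-trimethoxyphenyl)-4-[(trimethylsilyl)oxy]pentanoate | C[Si](C)(C)O[C@@H](C)[C@H](C(=C)C(=O)OC)c1cc(OC)c(OC)c(OC)c1 | intermediate (not isolated)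
7 | (4S,5S)-5-methyl-3-methylidene-4-(3,4,5-trimethoxyphenyl)oxolan-2-one | C=C1C(=O)O[C@@H](C)[C@H]1c1cc(OC)c(OC)c(OC)c1 | intermediate
8 | 1,3-dimethoxypropan-2-one | COCC(=O)COC | starting material
9 | 1,3-dimethoxypropan-2-one N,N-dimethylhydrazone | COCC(=NN(C)C)COC | intermediate
10 | lithium azaenolate of 9 | [Li]N(N(C)C)C(COC)=COC | intermediate (not isolated)
11 | lithium (4S,5S)-3-[3-(2,2-dimethylhydrazinylidene)-2,4-dimethoxybutyl]-5-methyl-4-(3,4,5-trimethoxyphenyl)-4,5-dihydrofuran-2-olate | [Li+].[O-]C1=C(CC(OC)C(=NN(C)C)COC)[C@H](c2cc(OC)c(OC)c(OC)c2)[C@H](C)O1 | intermediate (not isolated)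
12 | (3R,4S,5S)-3-[3-(2,2-dimethylhydrazinylidene)-2,4-dimethoxybutyl]-5-methyl-3-(prop-2-en-1-yl)-4-(3,4,5-trimethoxyphenyl)oxolan-2-one, chain epimers | C=CC[C@]1(CC(OC)C(=NN(C)C)COC)C(=O)O[C@@H](C)[C@H]1c1cc(OC)c(OC)c(OC)c1 | intermediate
13 | (3R,4S,5S)-3-(2,4-dimethoxy-3-oxobutyl)-5-methyl-3-(prop-2-en-1-yl)-4-(3,4,5-trimethoxyphenyl)oxolan-2-one, chain epimers | C=CC[C@]1(CC(OC)C(=O)COC)C(=O)O[C@@H](C)[C@H]1c1cc(OC)c(OC)c(OC)c1 | intermediate
14 | (4R)-4-[(1S,2S)-2-hydroxy-1-(3,4,5-trimethoxyphenyl)propyl]-2,6-dimethoxy-4-(prop-2-en-1-yl)cyclohexane-1,3-dione, C6 epimers | C=CC[C@@]1(CC(OC)C(=O)C(OC)C1=O)[C@@H]([C@H](C)O)c1cc(OC)c(OC)c(OC)c1 | intermediate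
15 | (2R,3S,3aR)-5,7-dimethoxy-2-methyl-3a-(prop-2-en-1-yl)-3-(3,4,5-trimethoxyphenyl)-3,3a,4,5-tetrahydro-1-benzofuran-6(2H)-one, C5 epimers | C=CC[C@]12CC(OC)C(=O)C(OC)=C1O[C@H](C)[C@H]2c1cc(OC)c(OC)c(OC)c1 | intermediate
16 | lithium (2R,3S,3aR)-5,7-dimethoxy-2-methyl-3a-(prop-2-en-1-yl)-3-(3,4,5-trimethoxyphenyl)-2,3,3a,4-tetrahydro-1-benzofuran-6-olate | [Li+].C=CC[C@]12CC(OC)=C([O-])C(OC)=C1O[C@H](C)[C@H]2c1cc(OC)c(OC)c(OC)c1 | intermediate (not isolated)
17 | (2R,3S,3aR,5S)-5,7-dimethoxy-2-methyl-3a-(prop-2-en-1-yl)-3-(3,4,5-trimethoxyphenyl)-3,3a,4,5-tetrahydro-1-benzofuran-6(2H)-one | C=CC[C@]12C[C@H](OC)C(=O)C(OC)=C1O[C@H](C)[C@H]2c1cc(OC)c(OC)c(OC)c1 | target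

## Step count and least certain steps

Total step count: 9. Longest linear sequence: 8 (steps 1, 2, 3, 5, 6, 7, 8, 9); step 4 is a one-step branch.

**Step 3 (key).** Enantio- or diastereocontrol may erode, and 4 may dimerise reductively. The γ-aryl reagent is bulkier than the parent reagent of this catalytic reaction, and acetaldehyde offers only methyl against hydrogen for facial discrimination. The fallback sets out from 4 and 5 and returns at 7. Indium powder in THF/water couples 4 with 5 in a Barbier reaction to the syn hydroxy ester F1 as the racemate. Acylation with vinyl acetate, catalysed by Candida antarctica lipase B, converts the (3R,4R)-enantiomer into acetate F2 and leaves the (3S,4S)-enantiomer of F1. p-Toluenesulfonic acid in CH2Cl2 then lactonises it to 7. Stereocontrol thus moves from a chiral catalyst to a kinetic resolution. Should the chromium addition prove anti-selective instead, the antipodal ligand and an acid-catalysed closure with retention in place of step 8 would lead to the same 15.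

**Step 8.** The ring may close with retention at C2, through activation of the dione oxygen instead of the alcohol or through a background acid-type condensation of 14 before the betaine acts. Elimination toward the styrene and participation of the electron-rich aryl group are further possibilities, because the carbinol is secondary and flanked by a benzylic C–H. The fallback sets out from 7 and returns at 15; it moves the inversion to the lactone stage and uses a sulfonate, whose site of activation is unambiguous. KOH in aqueous MeOH opens 7, and MeI in DMF alkylates the dry potassium carboxylate to the hydroxy ester F1 (here enantiopure). MsCl/Et3N gives mesylate F3. LiOH in aqueous THF saponifies the ester, and the carboxylate displaces the mesylate with inversion to the trans-lactone F4. The conditions of steps 5, 6 and 7 take F4 to hydrazone F5, ketone F6 and hydroxy dione F7. p-Toluenesulfonic acid in benzene with removal of water closes F7 with retention to 15. In this series the allylation rests on the aryl group alone.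

**Step 9.** Facial selectivity in the protonation may be poor, because the aryl group on C3 flanks the lower face near C4, and the centre may re-equilibrate on work-up. The fallback sets out from 15 and returns at 17. LiN(SiMe3)2 and then Me3SiCl give the silyl dienol ether F8. This is protonated under reagent control at −78 °C in toluene by the complex of one antipode of 1,1'-bi-2-naphthol with SnCl4, the antipode chosen to reinforce the substrate bias.

**Step 5.** Enolate 11 may start anionic oligomerisation of 7, and allylation of the hindered, fully substituted enolate may be incomplete. The fallback sets out from 7 and 9 and returns at 12; it separates the two bond formations. The Michael adduct is quenched with NH4Cl to lactone F9. After purification F9 is re-enolised with LiN(i-Pr)2 and allylated with allyl bromide under the same facial control.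

## Further compounds

F1 | step 3 | methyl (3S,4S)-4-hydroxy-2-methylidene-3-(3,4,5-trimethoxyphenyl)pentanoate (formed as the racemate in the fallback to step 3; the enantiomer carried on is drawn) | O[C@@H](C)[C@H](C(=C)C(=O)OC)c1cc(OC)c(OC)c(OC)c1
F2 | step 3 | methyl (3R,4R)-4-acetoxy-2-methylidene-3-(3,4,5-trimethoxyphenyl)pentanoate | CC(=O)O[C@H](C)[C@@H](C(=C)C(=O)OC)c1cc(OC)c(OC)c(OC)c1
F3 | step 8 | methyl (3S,4S)-4-[(methanesulfonyl)oxy]-2-methylidene-3-(3,4,5-trimethoxyphenyl)pentanoate | CS(=O)(=O)O[C@@H](C)[C@H](C(=C)C(=O)OC)c1cc(OC)c(OC)c(OC)c1
F4 | step 8 | (4S,5R)-5-methyl-3-methylidene-4-(3,4,5-trimethoxyphenyl)oxolan-2-one | C=C1C(=O)O[C@H](C)[C@H]1c1cc(OC)c(OC)c(OC)c1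
F5 | step 8 | (3R,4S,5R)-3-[3-(2,2-dimethylhydrazinylidene)-2,4-dimethoxybutyl]-5-methyl-3-(prop-2-en-1-yl)-4-(3,4,5-trimethoxyphenyl)oxolan-2-one, chain epimers | C=CC[C@]1(CC(OC)C(=NN(C)C)COC)C(=O)O[C@H](C)[C@H]1c1cc(OC)c(OC)c(OC)c1
F6 | step 8 | (3R,4S,5R)-3-(2,4-dimethoxy-3-oxobutyl)-5-methyl-3-(prop-2-en-1-yl)-4-(3,4,5-trimethoxyphenyl)oxolan-2-one, chain epimers | C=CC[C@]1(CC(OC)C(=O)COC)C(=O)O[C@H](C)[C@H]1c1cc(OC)c(OC)c(OC)c1
F7 | step 8 | (4R)-4-[(1S,2R)-2-hydroxy-1-(3,4,5-trimethoxyphenyl)propyl]-2,6-dimethoxy-4-(prop-2-en-1-yl)cyclohexane-1,3-dione, C6 epimers | C=CC[C@@]1(CC(OC)C(=O)C(OC)C1=O)[C@@H]([C@@H](C)O)c1cc(OC)c(OC)c(OC)c1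
F8 | step 9 | (2R,3S,3aR)-5,7-dimethoxy-2-methyl-3a-(prop-2-en-1-yl)-3-(3,4,5-trimethoxyphenyl)-6-[(trimethylsilyl)oxy]-2,3,3a,4-tetrahydro-1-benzofuran | C=CC[C@]12CC(OC)=C(O[Si](C)(C)C)C(OC)=C1O[C@H](C)[C@H]2c1cc(OC)c(OC)c(OC)c1
F9 | step 5 | (4R,5S)-3-[3-(2,2-dimethylhydrazinylidene)-2,4-dimethoxybutyl]-5-methyl-4-(3,4,5-trimethoxyphenyl)oxolan-2-one, epimers at C3 and in the chain | COCC(=NN(C)C)C(OC)CC1C(=O)O[C@@H](C)[C@H]1c1cc(OC)c(OC)c(OC)c1
A1 | alternative 1 | (3R,4S,5R)-3-[(2S)-3-(2,2-dimethylhydrazinylidene)-2,4-dimethoxybutyl]-5-methyl-3-(prop-2-en-1-yl)-4-(3,4,5-trimethoxyphenyl)oxolan-2-one | C=CC[C@]1(C[C@H](OC)C(=NN(C)C)COC)C(=O)O[C@H](C)[C@H]1c1cc(OC)c(OC)c(OC)c1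
A2 | alternative 2 | (3S,4S,5R)-5-methyl-2-oxo-3-(prop-2-en-1-yl)-4-(3,4,5-trimethoxyphenyl)oxolane-3-carbaldehyde | C=CC[C@]1(C=O)C(=O)O[C@H](C)[C@H]1c1cc(OC)c(OC)c(OC)c1
A3 | alternative 2 | (2R,3S,3aS)-5,7-dimethoxy-2-methyl-3a-(prop-2-en-1-yl)-3-(3,4,5-trimethoxyphenyl)-3,3a-dihydro-1-benzofuran-6(2H)-one | C=CC[C@]12C=C(OC)C(=O)C(OC)=C1O[C@H](C)[C@H]2c1cc(OC)c(OC)c(OC)c1
A4 | alternative 3 | tert-butyl (2S,3S)-6-(benzyloxy)-5,7-dimethoxy-3-(3,4,5-trimethoxyphenyl)-2,3-dihydro-1-benzofuran-2-carboxylate (trans) | c12cc(OC)c(OCc3ccccc3)c(OC)c1O[C@H](C(=O)OC(C)(C)C)[C@H]2c1cc(OC)c(OC)c(OC)c1
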